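All runs were computed with made-up constants, noise included.

**Early readings.** At early times target climbs faster in amber than in blue, 18.4 % against 8.3 % at 2.50 min, but amber then flattens, with 38.4 % at 20.0 min and 38.9 % at 30.0 min. I take the coupling partner as the limiting reagent, since its charge is 0.600 of the starting material's, and the second substrate competes for it.

| setting | blue | amber | autumn | spring |
|---|---|---|---|---|
| starting material | 0.010 M | 0.010 M | 0.010 M | 0.010 M |
| second substrate | 10 mM | 10 mM | 10.0 mM | 10.0 mM |
| coupling partner | 6 mM | 6 mM | 6.00 mM | 6.00 mM |
| free catalyst | 0.26 mM | 0.58 mM | 0.39 mM | 0.39 mM |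
| remark | run made earlier | run made earlier |  |  |
| time |  |  | 25 min | 80 min |

| run | time / min | target / % | over-reaction product / % | starting material / % | catalyst intermediate A / % |
|---|---|---|---|---|---|
| blue | 2.50 | 8.3 | 1.0 | 89.7 | 1.9 |
| blue | 5.00 | 16.8 | 0.1 | 81.9 | 2.4 |
| blue | 8.00 | 23.4 | 1.2 | 75.5 | 1.7 |
| blue | 15.0 | 32.4 | 0.3 | 65.0 | 2.1 |
| blue | 30.0 | 37.5 | 0.9 | 58.6 | 1.4 |
| amber | 2.50 | 18.4 | 0.2 | 78.0 | 2.9 |
| amber | 8.00 | 33.9 | 0.5 | 59.9 | 4.1 |
| amber | 15.0 | 37.5 | 1.4 | 56.9 | 5.1 |
| amber | 20.0 | 38.4 | 1.3 | 56.2 | 4.0 |
| amber | 30.0 | 38.9 | 1.4 | 56.0 | 4.1 |

(each reading ± 0.5 percentage points)

- which of these there is most of at the end, counted by the starting material in it, autumn (target / starting material / catalyst intermediate A / over-reaction product)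
- which of these there is most of at the end, counted by the starting material in it, spring (target / starting material / catalyst intermediate A / over-reaction product)
- amount of the one of these that there is most of at the end, in percent of the starting material charged, autumn
- amount of the one of these that there is most of at the end, in percent of the starting material charged, spring

**Coupling share.** So I carry the coupling share: the starting material coupled, as target or over-reaction product, per coupling partner charged, at equal charges of starting material and second substrate. Amber's last reading gives 0.672. The same reading puts 0.707 of amber's catalyst in intermediate A.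

**Turned round.** For target to lead, with over-reaction product near amber's 1.4 %, target must pass about 48.6 % of the charge, which is half of what intermediate A leaves uncaptured. The share gives autumn and spring, once their coupling partner is used, a coupled fraction of 40.3 %, so I expect starting material to lead, and I reckon 56.9 % of it for spring. Taking rates proportional to catalyst, autumn matches 16.8 min of amber, past 15.0 min, where target read 1.4 percentage points below its last reading. So I put autumn's starting material between 56.9 % and 58.3 %.

**The forecast.** It says starting material for both flasks, 58 % for autumn and 57 % for spring, “so starting material stays the largest species”.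

**The result.** Starting material stands at 57.5 % in autumn and 56.9 % in spring, more than target's 38.8 % in spring. Spring's coupling share is 0.666, with 0 % of its coupling partner left.

    coupling partner + catalyst intermediate B → free catalyst + second product (k = 11.0 /M/s)
    coupling partner + catalyst intermediate A → free catalyst + target (k = 8.70 /M/s)
    coupling partner + free catalyst + target → free catalyst + over-reaction product (k = 550 /M²/s)
    starting material + free catalyst ⇌ catalyst intermediate A (K = 13000 /M, k = 9.80 /M/s)
    second substrate + free catalyst ⇌ catalyst intermediate B (K = 2200 /M, k = 4.10 /M/s)

**Neighbouring flask.** Spring with coupling partner cut to 0.240 equiv gets from the share a coupled fraction of 16.1 %, and so 81.1 % of starting material left. That flask holds target at 16.7 % and starting material at 80.0 %.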